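## Structural features

Palisadin B is a trans-fused bicycle: a cyclohexane (ring A: C5a, C6, C7, C8, C9, C9a) shares the C5a–C9a bond with a 2,5-dihydro-oxepine (ring B: O1, C2, C3, C4, C5, C5a, C9a), whose ether oxygen sits on the fully substituted C9a and whose only unsaturation is the trisubstituted C3=C4 bond. Three stereocentres lie on ring A: the oxygen-bearing quaternary C9a (axial methyl), the methine C5a, and, across the gem-dimethyl carbon C6, the secondary bromide C7 (equatorial, cis to the C5 arm). The fourth, C2, lies across O1 and carries CH2Br on the same face as the C9a methyl; the configuration is (2R,5aS,7S,9aS). The C9a methyl and the axial C6 methyl are syn-diaxial, so the C5a–C9a bond must be built against this strain. Fragile groups are the C7 bromide (reduction, elimination, cationic rearrangement under ionising or halophilic conditions such as AgBF4), the allylic C2–O1 ether, the primary bromide β to oxygen and, in intermediates, a free C9a hydroxyl trans-1,4 to the bromide, which strong base could turn into an oxygen bridge. The real difficulty lies in three places: the congested C5a–C9a bond with its two stereocentres, a bromine of defined configuration on a carbon next to a quaternary centre, and a seven-membered ether closed from a tertiary alcohol with control of the remote C2. The key step uses the fact that in an open chain C9a is a methyl ketone carbon and C5a the β-carbon of an enoate, 1,6-related through C9, C8, C7 and C6; both are electrophiles, and one-electron reduction reverses the polarity of C9a so that ring A closes between them with C7 as the only stereocentre present.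

## Logic of the disconnections

22 to 21: the primary C–Br bond on the C2 side arm is cut. This is the most labile function, so it comes last; 21 carries a hydroxyl that can arise from a C=C bond. The forward substitution must be neutral enough to leave C7–Br and the allylic ether untouched.

21 to 19 (through 20): C2–H and CH2–O are removed across an exocyclic C2=CH2 bond. C2 becomes planar, so ring B can be closed without a stereochemical demand. The forward anti-Markovnikov hydration must deliver hydrogen to C2 from the face opposite the C9a methyl.

19 to 18: O1–C2 is cut. An ether at a tertiary oxygen cannot be made by alkylation, but O–H can be added across an alkyne. Ring B opens to a monocyclic tertiary alcohol. The forward step needs attack at the internal alkyne carbon (7-exo-dig), which requires the Z-alkene.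

18 to 15 and 16 (through 17): the sp–sp2 bond C2–C3 is cut. Two carbons leave as a commercial alkyne. The coupling must retain the olefin geometry and ignore the alkyl bromide.

15 to 10 and 11 (through 12, 13, 14): C3=C4 is cut. The side arm shrinks to a two-carbon aldehyde equivalent. The olefination must place iodine cis to the chain and tolerate the free C9a hydroxyl.

10 to 9: the oxidation level of C4 is adjusted, which exposes the ester formed in the ring closure.

9 to 8: C5a–C9a is cut. Ring A and two stereocentres disappear and an open chain with a single stereocentre remains. The forward step must join two electrophilic carbons, spare C–Br, and set C5a and C9a from C7.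

8 to 7: the C9a carbonyl is traced to a terminal C=C. A γ-bromo ketone would close to a cyclopropane under base, so the ketone is unveiled only after all basic steps. An alkene needs no protection steps and, unlike an acetal, has no oxygen that could displace an activated C7 leaving group through a five-membered oxonium ion. The oxidation must be Markovnikov-selective beside an enoate and a bromide.

7 to 5 and 6: C5=C5a is cut. Two carbons come from a commercial phosphonate. The olefination must give the E-enoate under weakly basic conditions.

5 to 4: the oxidation level at C5a is adjusted; the ester is the group that arrives with the aldol.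

4 to 3: C7–Br is traced to C7–OH of opposite configuration, because a carbinol stereocentre is available by asymmetric aldol. The inversion is placed where the adjacent quaternary carbon bears an ester, which disfavours ionisation and offers no α-hydrogen. Bromine must be in place before ring closure, since it is the element that orients the fold.

3 to 1 and 2: C6–C7 is cut. Two commercial fragments remain and the quaternary C6 arrives complete. The aldol needs enantiofacial control by a chiral promoter.

## Other disconnections considered

Alternative 1: The cut takes O1 out from between C2 and C9a, so that lactone A2 goes back to the carbocyclic α-methyl enone A1, a trans-decalone with C9a as the angular quaternary carbon. Forward, buffered mCPBA adds to the C2 carbonyl and the tertiary C9a migrates to oxygen with retention (Baeyer–Villiger).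
- In its favour: C9a is set beforehand as an all-carbon centre by enantioselective Robinson annulation chemistry and is transferred to oxygen stereospecifically. C5a and C7 are then set on a rigid trans-decalin. On stereochemical security of ring A this plan is better than the chosen one, whose relay from C7 to C5a rests on a small conformational bias.
- Also better: the ring B olefin cannot have the wrong geometry, and C–Br never meets a reductant.
- Against it: the carbonyl is conjugated and flanked by a quaternary carbon, so peracid addition is slow and competes with vinyl migration and epoxidation.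
- Equal: the C7 bromide again needs inversion at a neopentyl carbinol, and A2 still needs methylenation, hydroboration and bromination, the same three operations as after 19.
- Step economy: roughly equal, since A1 is about nine steps from commercial material. Its key step forms no C–C bond and no stereocentre.

Alternative 2: The cut excises C3. C2–C3 and C3–C4 are broken and ring B contracts to dihydropyran A3, whose enol ether double bond joins C2 and C4. Forward, dibromocarbene gives the dibromocyclopropane A4; AgBF4 removes one bromide with ring opening, and Et3SiH delivers hydride to C2 to give A5.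
- In its favour: two C–C bonds and the seven-membered ring form in one operation. The C2 side arm is already present, so no labile 2-alkoxydiene such as 19 is handled (better). The olefin geometry is fixed by the ring (better).
- Against it: AgBF4 is a halophile, and the neopentyl C7–Br is the kind of bond it can ionise with rearrangement; the chosen route uses no such reagent (worse here).
- Equal: hydride must find C2 and the correct face, a problem of the same kind as the hydroboration of 19.
- Step economy: worse. Methylation of the vinylic bromide, desilylation and bromination follow, and A3 itself presupposes ring A with all three stereocentres plus an enol ether synthesis. The plan leaves the C5a–C9a problem to other chemistry.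

Alternative 3: The cut is O1–C2; the 2-methylene oxepene A7 goes back to the (Z)-enyne tertiary alcohol A6. Forward, Ph3PAuNTf2 activates the terminal alkyne and the C9a hydroxyl adds to its internal carbon, 7-exo-dig. A6 and A7 are the same structures as 18 and 19, and the chosen route uses this closure as step 10; the plans differ in which bond is treated as strategic.
- In its favour: the closure is catalytic, redox-neutral and free of by-products, avoids alkylating a tertiary alcohol and tolerates C–Br. On the O1–C2 problem it is the equal of the chosen plan by definition.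
- Against it as the central idea: it forms no C–C bond and no stereocentre, leaves C2 planar, and carries its own risks (attack at C4, hydration, lability of the enol ether).
- It presupposes A6, whose ring A is the real problem, so step economy is equal at best.
- A plan that made A6 from a rigid cyclic precursor could set C5a and C9a more securely than the chosen ring closure; that point is conceded.

Key step: step 6

Remarks. Atoms are numbered as in the target (1-benzoxepine numbering) in all intermediates. The (S)-valine-derived promoter of step 1 is assumed to give the (3R) carbinol with an unbranched aliphatic aldehyde; if the sense were opposite, the (R)-valine reagent would be used in the same way.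

## Steps

Step 1
Reactants: 1 pent-4-enal; 2 1-methoxy-2-methyl-1-(trimethylsilyloxy)prop-1-ene
Product: 3 methyl (3R)-3-hydroxy-2,2-dimethylhept-6-enoate
Conditions: N-Ts-(S)-valine (1.1 equiv), BH3·THF (1.0 equiv), CH2Cl2, 0 °C → rt; then 1 and 2, −78 °C; pH 7 buffer, then 1 M HCl
Reagents that add atoms: none
Why: Oxazaborolidinone-promoted asymmetric Mukaiyama aldol; the boron-bound aldehyde exposes one face to the tetrasubstituted silyl ketene acetal, forming C6–C7 and the (R) carbinol at C7 that inversion will turn into the (S) bromide; the borane is consumed in making the promoter, so the terminal alkene is not hydroborated.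

Step 2
Reactants: 3 methyl (3R)-3-hydroxy-2,2-dimethylhept-6-enoate
Product: 4 methyl (3S)-3-bromo-2,2-dimethylhept-6-enoate
Conditions: CBr4, PPh3, toluene, 0 → 60 °C
Reagents that add atoms: carbon tetrabromide, BrC(Br)(Br)Br
Why: Appel reaction; bromide displaces the alkoxyphosphonium group from the rear and inverts C7 to (S); the ester on the adjacent quaternary carbon disfavours ionisation and 1,2-shift and there is no α-hydrogen, so the only competing path is elimination toward C8.

Step 3
Reactants: 4 methyl (3S)-3-bromo-2,2-dimethylhept-6-enoate
Product: 5 (3S)-3-bromo-2,2-dimethylhept-6-enal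
Conditions: i-Bu2AlH (1.1 equiv), CH2Cl2, −78 °C; MeOH, then aq. KNaC4H4O6
Reagents that add atoms: none
Why: Partial reduction of an α-quaternary ester, whose i-Bu2Al-bound hemiacetal persists at −78 °C and releases the aldehyde on work-up; without an α-hydrogen the β-bromo aldehyde can neither eliminate nor epimerise, and any over-reduced alcohol can be returned with Dess–Martin periodinane.

Step 4
Reactants: 5 (3S)-3-bromo-2,2-dimethylhept-6-enal; 6 trimethyl phosphonoacetate
Product: 7 methyl (2E,5S)-5-bromo-4,4-dimethylnona-2,8-dienoate
Conditions: 6, NaH, THF, 0 °C; then 5, 0 °C → rt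
Reagents that add atoms: none
Why: Horner–Wadsworth–Emmons olefination; α-branched aldehydes give the E-enoate, the phosphonate anion is too weak a base to eliminate the neopentyl bromide, and collapse to the oxaphosphetane outpaces any fragmentation of the transient alkoxide.

Step 5
Reactants: 7 methyl (2E,5S)-5-bromo-4,4-dimethylnona-2,8-dienoate
Product: 8 methyl (2E,5S)-5-bromo-4,4-dimethyl-8-oxonon-2-enoate
Conditions: PdCl2 (10 mol %), CuCl (30 mol %), O2 (1 atm), DMF/H2O 7:1, rt
Reagents that add atoms: water, O
Why: Tsuji–Wacker oxidation; divalent palladium hydroxypalladates the monosubstituted alkene in the Markovnikov sense, while the electron-poor disubstituted enoate and the alkyl bromide do not react; unveiling the ketone only now keeps the γ-bromo ketone away from base.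

Step 6
Reactants: 8 methyl (2E,5S)-5-bromo-4,4-dimethyl-8-oxonon-2-enoate
Product: 9 methyl 2-[(1S,3S,6S)-3-bromo-6-hydroxy-2,2,6-trimethylcyclohexyl]acetate
Conditions: SmI2 (2.5 equiv, 0.1 M in THF), MeOH (4 equiv), THF, −78 → −20 °C, no HMPA; aq. NH4Cl
Reagents that add atoms: none
Why: SmI2 transfers one electron to the keto enoate to give a ketyl at C9a, this nucleophilic radical adds to C5a (the β-carbon of the E-enoate), and a second electron turns the α-ester radical into a trivalent samarium enolate that MeOH protonates at C5. The closest known reaction type is the SmI2-mediated ketyl–olefin (reductive carbonyl–alkene) cyclisation of keto enoates to trans-2-hydroxycycloalkyl acetates. Ring A closes 6-exo-trig through a chair whose tether contains the gem-dimethyl carbon C6, which favours folding (Thorpe–Ingold effect). At C9a the solvated O–Sm group takes the equatorial site turned away from the ester (an E-enoate cannot chelate), so the methyl becomes axial and O1 ends trans to the C5 arm. At C5a the enoate stays equatorial, and the equatorial preference of the C7 bromine selects the chair that puts the arm cis to Br, giving (5aS,9aS) from (7S). The step needs chemoselectivity for the carbonyl and enoate over C–Br, which the absence of HMPA and the low temperature should secure, because unactivated secondary bromides are reduced only by the much stronger SmI2–HMPA system. It also needs the relay from C7, which rests on a small conformational bias and is the softer of the two stereochemical elements; the trans relation of O1 and C5 is the firmer one. The hindered C5a is reached because the addition is intramolecular and radical additions tolerate a neopentyl β-carbon far better than polar ones.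

Step 7
Reactants: 9 methyl 2-[(1S,3S,6S)-3-bromo-6-hydroxy-2,2,6-trimethylcyclohexyl]acetate
Product: 10 (3aS,5S,7aS)-5-bromo-4,4,7a-trimethyloctahydro-1-benzofuran-2-ol
Conditions: i-Bu2AlH (2.3 equiv), CH2Cl2, −78 °C; aq. KNaC4H4O6
Reagents that add atoms: none
Why: Reduction of a γ-hydroxy ester to the lactol; the first equivalent deprotonates the hydroxyl, the second reduces the ester to an i-Bu2Al-bound hemiacetal held by the neighbouring alkoxide, and work-up gives the trans-fused lactol in equilibrium with its hydroxy aldehyde.

Step 8
Reactants: 10 (3aS,5S,7aS)-5-bromo-4,4,7a-trimethyloctahydro-1-benzofuran-2-ol; 11 ethyltriphenylphosphonium iodide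
Product: 15 (1S,2S,4S)-4-bromo-2-[(2Z)-3-iodobut-2-en-1-yl]-1,3,3-trimethylcyclohexan-1-ol, via ethylidenetriphenylphosphorane 12 (not isolated), via (1-iodoethyl)triphenylphosphonium iodide 13 (not isolated), via (1-iodoethylidene)triphenylphosphorane 14 (not isolated)
Conditions: 11, n-BuLi, THF, 0 °C → rt; I2, −78 °C; NaN(SiMe3)2, −78 → −20 °C; then 10, −78 °C → rt
Reagents that add atoms: iodine, II
Why: Wittig olefination with an α-iodo ylide (Stork–Zhao type); the non-stabilised ylide reacts with the open hydroxy aldehyde form of 10 under kinetic control to give the (Z)-2-iodoalkene with iodine cis to the chain, the geometry ring B needs.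

Step 9
Reactants: 15 (1S,2S,4S)-4-bromo-2-[(2Z)-3-iodobut-2-en-1-yl]-1,3,3-trimethylcyclohexan-1-ol; 16 ethynyltrimethylsilane
Product: 18 (1S,2S,4S)-4-bromo-1,3,3-trimethyl-2-[(2Z)-3-methylpent-2-en-4-yn-1-yl]cyclohexan-1-ol, via trimethylsilyl enyne 17 (not isolated)
Conditions: PdCl2(PPh3)2 (5 mol %), CuI (10 mol %), Et3N, THF, rt; then MeOH, K2CO3, rt
Reagents that add atoms: none
Why: Sonogashira coupling proceeds with retention of the olefin geometry, and the secondary alkyl bromide does not add oxidatively to zerovalent palladium at room temperature; methanolysis of the C–Si bond in the same flask frees the terminal alkyne.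

Step 10
Reactants: 18 (1S,2S,4S)-4-bromo-1,3,3-trimethyl-2-[(2Z)-3-methylpent-2-en-4-yn-1-yl]cyclohexan-1-ol
Product: 19 (5aS,7S,9aS)-7-bromo-3,6,6,9a-tetramethyl-2-methylidene-2,5,5a,6,7,8,9,9a-octahydro-1-benzoxepine
Conditions: Ph3PAuNTf2 (5 mol %), CH2Cl2, 4 Å MS, 0 °C → rt; Et3N quench, filtration through basic Al2O3
Reagents that add atoms: none
Why: Intramolecular alkyne hydroalkoxylation; cationic monovalent gold activates the terminal alkyne, the C9a hydroxyl attacks the internal carbon anti to the metal (7-exo-dig) and protodeauration gives the exocyclic enol ether; the Z-alkene and the equatorial bonds at C5a and C9a hold O1 and C2 within reach, and the neutral conditions spare C–Br.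

Step 11
Reactants: 19 (5aS,7S,9aS)-7-bromo-3,6,6,9a-tetramethyl-2-methylidene-2,5,5a,6,7,8,9,9a-octahydro-1-benzoxepine
Product: 21 [(2R,5aS,7S,9aS)-7-bromo-3,6,6,9a-tetramethyl-2,5,5a,6,7,8,9,9a-octahydro-1-benzoxepin-2-yl]methanol, via B-alkyl-9-borabicyclononane 20 (not isolated)
Conditions: 9-BBN (1.5 equiv), THF, 0 °C → rt; then aq. NaOH, H2O2, 0 °C
Reagents that add atoms: hydrogen peroxide, OO
Why: Hydroboration–oxidation of an exocyclic enol ether; boron goes to the terminal carbon for steric and electronic reasons and hydrogen to C2 from the face opposite the C9a methyl, which sets C2 as (R) with the hydroxymethyl group cis to that methyl; the trisubstituted C3=C4 bond is too hindered for 9-BBN and the C–B bond is oxidised with retention.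

Step 12
Reactants: 21 [(2R,5aS,7S,9aS)-7-bromo-3,6,6,9a-tetramethyl-2,5,5a,6,7,8,9,9a-octahydro-1-benzoxepin-2-yl]methanol
Product: 22 palisadin B
Conditions: CBr4, PPh3, 2,6-lutidine, CH2Cl2, 0 °C
Reagents that add atoms: carbon tetrabromide, BrC(Br)(Br)Br
Why: Appel reaction at an unhindered primary alcohol; the neutral, buffered conditions leave the allylic ether, the olefin and the secondary bromide untouched, and no stereocentre is involved.

## Compound list

1 | pent-4-enal | C=CCCC=O | starting material
2 | 1-methoxy-2-methyl-1-(trimethylsilyloxy)prop-1-ene | COC(O[Si](C)(C)C)=C(C)C | starting material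
3 | methyl (3R)-3-hydroxy-2,2-dimethylhept-6-enoate | C=CCC[C@@H](O)C(C)(C)C(=O)OC | intermediate
4 | methyl (3S)-3-bromo-2,2-dimethylhept-6-enoate | C=CCC[C@H](Br)C(C)(C)C(=O)OC | intermediate
5 | (3S)-3-bromo-2,2-dimethylhept-6-enal | C=CCC[C@H](Br)C(C)(C)C=O | intermediate
6 | trimethyl phosphonoacetate | COC(=O)CP(=O)(OC)OC | starting material
7 | methyl (2E,5S)-5-bromo-4,4-dimethylnona-2,8-dienoate | C=CCC[C@H](Br)C(C)(C)/C=C/C(=O)OC | intermediate
8 | methyl (2E,5S)-5-bromo-4,4-dimethyl-8-oxonon-2-enoate | CC(=O)CC[C@H](Br)C(C)(C)/C=C/C(=O)OC | intermediate
9 | methyl 2-[(1S,3S,6S)-3-bromo-6-hydroxy-2,2,6-trimethylcyclohexyl]acetate | COC(=O)C[C@H]1C(C)(C)[C@@H](Br)CC[C@]1(C)O | intermediate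
10 | (3aS,5S,7aS)-5-bromo-4,4,7a-trimethyloctahydro-1-benzofuran-2-ol (both C2 epimers, in equilibrium with the hydroxy aldehyde) | OC1C[C@H]2C(C)(C)[C@@H](Br)CC[C@]2(C)O1 | intermediate
11 | ethyltriphenylphosphonium iodide | CC[P+](c1ccccc1)(c1ccccc1)c1ccccc1.[I-] | starting material
12 | ethylidenetriphenylphosphorane | CC=P(c1ccccc1)(c1ccccc1)c1ccccc1 | intermediate (not isolated)
13 | (1-iodoethyl)triphenylphosphonium iodide | CC(I)[P+](c1ccccc1)(c1ccccc1)c1ccccc1.[I-] | intermediate (not isolated)
14 | (1-iodoethylidene)triphenylphosphorane | CC(I)=P(c1ccccc1)(c1ccccc1)c1ccccc1 | intermediate (not isolated)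
15 | (1S,2S,4S)-4-bromo-2-[(2Z)-3-iodobut-2-en-1-yl]-1,3,3-trimethylcyclohexan-1-ol | C/C(I)=C/C[C@H]1C(C)(C)[C@@H](Br)CC[C@]1(C)O | intermediate
16 | ethynyltrimethylsilane | C#C[Si](C)(C)C | starting material
17 | (1S,2S,4S)-4-bromo-1,3,3-trimethyl-2-[(2Z)-3-methyl-5-(trimethylsilyl)pent-2-en-4-yn-1-yl]cyclohexan-1-ol | C/C(C#C[Si](C)(C)C)=C/C[C@H]1C(C)(C)[C@@H](Br)CC[C@]1(C)O | intermediate (not isolated)
18 | (1S,2S,4S)-4-bromo-1,3,3-trimethyl-2-[(2Z)-3-methylpent-2-en-4-yn-1-yl]cyclohexan-1-ol | C/C(C#C)=C/C[C@H]1C(C)(C)[C@@H](Br)CC[C@]1(C)O | intermediate
19 | (5aS,7S,9aS)-7-bromo-3,6,6,9a-tetramethyl-2-methylidene-2,5,5a,6,7,8,9,9a-octahydro-1-benzoxepine | CC1=CC[C@H]2C(C)(C)[C@@H](Br)CC[C@]2(C)OC1=C | intermediate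
20 | 9-{[(2S,5aS,7S,9aS)-7-bromo-3,6,6,9a-tetramethyl-2,5,5a,6,7,8,9,9a-octahydro-1-benzoxepin-2-yl]methyl}-9-borabicyclo[3.3.1]nonane (C2–H on the face opposite the C9a methyl) | CC1=CC[C@H]2C(C)(C)[C@@H](Br)CC[C@]2(C)O[C@H]1CB1C2CCCC1CCC2 | intermediate (not isolated)
21 | [(2R,5aS,7S,9aS)-7-bromo-3,6,6,9a-tetramethyl-2,5,5a,6,7,8,9,9a-octahydro-1-benzoxepin-2-yl]methanol | CC1=CC[C@H]2C(C)(C)[C@@H](Br)CC[C@]2(C)O[C@H]1CO | intermediate
22 | palisadin B, (2R,5aS,7S,9aS)-7-bromo-2-(bromomethyl)-3,6,6,9a-tetramethyl-2,5,5a,6,7,8,9,9a-octahydro-1-benzoxepine | CC1=CC[C@H]2C(C)(C)[C@@H](Br)CC[C@]2(C)O[C@H]1CBr | target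

## Step count and least certain steps

Total: 12 steps. Longest linear sequence: 12 steps (1 to 22).

Step 6 (key step). The most likely failure is poor facial selectivity at C5a, and with it C9a, relative to C7. A bromine next to a gem-dimethyl carbon has only a small preference for the equatorial site, so the two chairs that both give the trans O1/C5 relation may be populated together. The two diastereomers of 9 would differ in the axial or equatorial position of bromine and should be separable. A second risk is unproductive reduction of the ketone, or slow loss of bromine with excess reagent. The fallback closes the same bond through a neutral radical made without a reducing metal, but it does not strengthen the relay from C7. It sets out from 8: TBSOTf and Et3N in CH2Cl2 should give methyl (2E,5S)-5-bromo-8-[(tert-butyldimethylsilyl)oxy]-4,4-dimethylnona-2,8-dienoate F1 (its internal enol ether isomer leads to the same radical). Hydrogen atom transfer from the hydride formed from Fe(acac)3 (trivalent iron) and PhSiH3 in EtOH at 60 °C would generate the tertiary α-silyloxy radical at C9a, which adds 6-exo to the enoate (intramolecular Giese-type reductive olefin coupling). The product would be methyl 2-[(1S,3S,6S)-3-bromo-6-[(tert-butyldimethylsilyl)oxy]-2,2,6-trimethylcyclohexyl]acetate F2, and HF·pyridine would return 9. No electron-transfer reagent meets C–Br, and the large silyloxy group fixes the orientation at C9a; if this fold is no more selective, separation at 9 remains.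

Step 2. The most likely failure is elimination toward C8 or stalling of the alkoxyphosphonium salt, because rear-side attack at a carbinol carbon flanked by a quaternary centre is slow. The fallback separates activation from displacement. It sets out from 3: Tf2O and pyridine in CH2Cl2 at −40 °C should give methyl (3R)-2,2-dimethyl-3-(trifluoromethanesulfonyloxy)hept-6-enoate F3, which the ester-bearing neighbour protects from ionisation. Bu4NBr in toluene at 0 °C to rt would then displace the triflate with inversion and come back to 4.

Step 8. The most likely failure is slow opening of the lactol, so that the thermally labile ylide 14 decays before it olefinates; the sodium alkoxide formed meanwhile also sits trans-1,4 to the bromide. The fallback offers the ylide a true aldehyde. It sets out from 9: TESOTf and 2,6-lutidine would give methyl 2-[(1S,3S,6S)-3-bromo-2,2,6-trimethyl-6-(triethylsilyloxy)cyclohexyl]acetate F4. i-Bu2AlH at −78 °C would give 2-[(1S,3S,6S)-3-bromo-2,2,6-trimethyl-6-(triethylsilyloxy)cyclohexyl]acetaldehyde F5. Ylide 14, made as in step 8, would give {[(1S,2S,4S)-4-bromo-2-[(2Z)-3-iodobut-2-en-1-yl]-1,3,3-trimethylcyclohexyl]oxy}triethylsilane F6, and HF·pyridine would come back to 15.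

Step 10. The most likely failure is attack of the hydroxyl at another position of the activated enyne (conjugate attack at C4 to a tetrahydrofuran), hydration of the alkyne, or acid-induced isomerisation of the labile 2-alkoxydiene. The fallback makes O1–C2 at the carbonyl level. It sets out from 15: Pd(PPh3)4, CO (1 atm) and Et3N in MeCN at 60 °C would effect intramolecular alkoxycarbonylation of the vinyl iodide to (5aS,7S,9aS)-7-bromo-3,6,6,9a-tetramethyl-5,5a,6,7,8,9-hexahydro-1-benzoxepin-2(9aH)-one F7 (the same structure as A2). Petasis methylenation with Cp2TiMe2 in toluene at 70 °C would come back to 19.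

Step 11. The most likely failure is poor facial selectivity at C2, because the bulk of the borane sits on the exocyclic carbon, far from the C9a methyl; protonolysis of the enol ether and β-alkoxy elimination of the organoborane are secondary risks. The fallback moves the stereo-determining event onto the ring carbon. It sets out from 19: dimethyldioxirane in acetone/CH2Cl2 at −78 °C should epoxidise the enol ether from the face opposite the C9a methyl to (2R,5aS,7S,9aS)-7-bromo-3,6,6,9a-tetramethyl-5,5a,6,7,8,9-hexahydro-9aH-spiro[1-benzoxepine-2,2′-oxirane] F8. i-Bu2AlH at −78 °C would open the acetal C–O bond and deliver hydride to C2 (enol ether epoxidation–reductive opening), coming back to 21.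

## Further compounds

F1 | step 6 | methyl (2E,5S)-5-bromo-8-[(tert-butyldimethylsilyl)oxy]-4,4-dimethylnona-2,8-dienoate | C=C(O[Si](C)(C)C(C)(C)C)CC[C@H](Br)C(C)(C)/C=C/C(=O)OC
F2 | step 6 | methyl 2-[(1S,3S,6S)-3-bromo-6-[(tert-butyldimethylsilyl)oxy]-2,2,6-trimethylcyclohexyl]acetate | COC(=O)C[C@H]1C(C)(C)[C@@H](Br)CC[C@]1(C)O[Si](C)(C)C(C)(C)C
F3 | step 2 | methyl (3R)-2,2-dimethyl-3-(trifluoromethanesulfonyloxy)hept-6-enoate | C=CCC[C@@H](OS(=O)(=O)C(F)(F)F)C(C)(C)C(=O)OC
F4 | step 8 | methyl 2-[(1S,3S,6S)-3-bromo-2,2,6-trimethyl-6-(triethylsilyloxy)cyclohexyl]acetate | COC(=O)C[C@H]1C(C)(C)[C@@H](Br)CC[C@]1(C)O[Si](CC)(CC)CC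
F5 | step 8 | 2-[(1S,3S,6S)-3-bromo-2,2,6-trimethyl-6-(triethylsilyloxy)cyclohexyl]acetaldehyde | O=CC[C@H]1C(C)(C)[C@@H](Br)CC[C@]1(C)O[Si](CC)(CC)CC
F6 | step 8 | {[(1S,2S,4S)-4-bromo-2-[(2Z)-3-iodobut-2-en-1-yl]-1,3,3-trimethylcyclohexyl]oxy}triethylsilane | C/C(I)=C/C[C@H]1C(C)(C)[C@@H](Br)CC[C@]1(C)O[Si](CC)(CC)CC
F7 | step 10 | (5aS,7S,9aS)-7-bromo-3,6,6,9a-tetramethyl-5,5a,6,7,8,9-hexahydro-1-benzoxepin-2(9aH)-one | CC1=CC[C@H]2C(C)(C)[C@@H](Br)CC[C@]2(C)OC1=O
F8 | step 11 | (2R,5aS,7S,9aS)-7-bromo-3,6,6,9a-tetramethyl-5,5a,6,7,8,9-hexahydro-9aH-spiro[1-benzoxepine-2,2′-oxirane] | CC1=CC[C@H]2C(C)(C)[C@@H](Br)CC[C@]2(C)O[C@@]13CO3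
A1 | alternative 1 | (4aR,6S,8aS)-6-bromo-2,5,5,8a-tetramethyl-4a,5,6,7,8,8a-hexahydronaphthalen-1(4H)-one | CC1=CC[C@H]2C(C)(C)[C@@H](Br)CC[C@]2(C)C1=O
A2 | alternative 1 | (5aS,7S,9aS)-7-bromo-3,6,6,9a-tetramethyl-5,5a,6,7,8,9-hexahydro-1-benzoxepin-2(9aH)-one | CC1=CC[C@H]2C(C)(C)[C@@H](Br)CC[C@]2(C)OC1=O
A3 | alternative 2 | tert-butyl{[(4aS,6S,8aS)-6-bromo-5,5,8a-trimethyl-4a,5,6,7,8,8a-hexahydro-4H-chromen-2-yl]methoxy}dimethylsilane | CC(C)(C)[Si](C)(C)OCC1=CC[C@H]2C(C)(C)[C@@H](Br)CC[C@]2(C)O1
A4 | alternative 2 | dibromocarbene adduct of A3 (cyclopropane across C2 and C4, CBr2 as C3) | BrC1(Br)C2C[C@H]3C(C)(C)[C@@H](Br)CC[C@]3(C)OC12CO[Si](C)(C)C(C)(C)C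
A5 | alternative 2 | 3-bromo oxepene with C2 set, tert-butyldimethylsilyl ether | BrC1=CC[C@H]2C(C)(C)[C@@H](Br)CC[C@]2(C)O[C@H]1CO[Si](C)(C)C(C)(C)C
A6 | alternative 3 | (1S,2S,4S)-4-bromo-1,3,3-trimethyl-2-[(2Z)-3-methylpent-2-en-4-yn-1-yl]cyclohexan-1-ol | C/C(C#C)=C/C[C@H]1C(C)(C)[C@@H](Br)CC[C@]1(C)O
A7 | alternative 3 | (5aS,7S,9aS)-7-bromo-3,6,6,9a-tetramethyl-2-methylidene-2,5,5a,6,7,8,9,9a-octahydro-1-benzoxepine | CC1=CC[C@H]2C(C)(C)[C@@H](Br)CC[C@]2(C)OC1=C
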